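Take the ratio of uncatalysed product V to target P in each earlier run, summed over its samples, and multiply it by the free catalyst charged, C.

| flask | starting material | second substrate | coupling partner | free catalyst | remark | time |
|---|---|---|---|---|---|---|
| larch | 1 mM | 0.50 mM | 2 mM | 1.4 µM | run made earlier |  |
| birch | 1 mM | 0.50 mM | 2 mM | 2.2 µM | run made earlier |  |
| ash | 1 mM | 0.50 mM | 4 mM | 1 µM | run made earlier |  |
| flask | 1.0 mM | 0.500 mM | 2.00 mM | 1.0 µM |  | 25 min |

| run | time / min | target / % | uncatalysed product / % |
|---|---|---|---|
| larch | 4.00 | 84 | 16 |
| larch | 8.00 | 84 | 18 |
| larch | 12.0 | 82 | 18 |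
| larch | 15.0 | 82 | 17 |
| larch | 20.0 | 83 | 16 |
| larch | 25.0 | 83 | 19 |
| birch | 2.00 | 86 | 12 |
| birch | 3.00 | 90 | 13 |
| birch | 6.00 | 86 | 10 |
| birch | 10.0 | 88 | 13 |
| birch | 15.0 | 87 | 12 |
| birch | 25.0 | 90 | 12 |
| ash | 5.00 | 70 | 30 |
| ash | 10.0 | 72 | 31 |
| ash | 15.0 | 70 | 33 |
| ash | 20.0 | 67 | 30 |
| ash | 25.0 | 69 | 33 |

(each reading ± 1.5 percentage points)

- why nothing more happens at 25 min, or that something still does (it is still moving / forward and back rates have come level / the coupling partner has run out first / all of the starting material has reacted / no working catalyst is left)
- amount of target at 25 min, in percent of the starting material charged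
- amount of uncatalysed product at 25 min, in percent of the starting material charged

- the analysis behind the earlier runs scatters by 1.5 percentage points, standard deviation
- the reaction counts as stopped when no species that holds the starting material changes by six tenths of a point or more over the second half of the time

Larch and birch have the new flask's coupling partner charge and differ in C, so set them side by side:

s(larch) = C × ΣV/ΣP = 0.292 µM

s(birch) = C × ΣV/ΣP = 0.301 µM

These two readings nearly coincide, so carry their mean, 0.296 µM, as the split number s: the catalyst charged times the selectivity factor V/P at this partner charge. Ash differs from larch and birch in both C and coupling partner, at 4 mM, but s already has C multiplied in; ash reads 0.451 µM, higher than s, so if the rise belongs to the partner, s climbs with partner by 0.0773 µM mM⁻¹.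

For the new flask, my own reckoning runs:

V/P = s/C = 0.296

P = 1/(1 + V/P) = 77.1%, V = 22.9%

Larch already lay flat at 4.00 min, so if pace follows C, the new flask's knee comes by 5.60 min, earlier than 25 min. Target climbs at 0.138 mM min⁻¹ or steeper, bends, and lies level at 77.1%, with uncatalysed product level beneath it at 22.9%. Ash, at this same C, already accounts for 100% of its starting material at 5.00 min.

Now go round once more. If P and V each take one partner, together they take 1.0 mM of the 2.00 mM whatever the split, the same fall as in larch and birch, so s stands uncorrected.

The forecast says all of the starting material has reacted, with 77% target and 23% uncatalysed product, holding that “the split is inversely proportional to catalyst”.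

In the new flask all of the starting material has reacted, with 78.5% target and 21.5% uncatalysed product.

    starting material + free catalyst ⇌ catalyst intermediate A (K = 350 M⁻¹, k = 2.60 × 10⁵ M⁻¹ s⁻¹)
    coupling partner + catalyst intermediate A → free catalyst + target (k = 5.70 × 10⁵ M⁻¹ s⁻¹)
    second substrate + free catalyst ⇌ catalyst intermediate B (K = 2100 M⁻¹, k = 1.50 × 10⁵ M⁻¹ s⁻¹)
    coupling partner + catalyst intermediate B → free catalyst + second product (k = 15000 M⁻¹ s⁻¹)
    starting material + coupling partner → uncatalysed product (k = 19.0 M⁻¹ s⁻¹)
    2 second substrate → self-condensation product (k = 410 M⁻¹ s⁻¹)

The new flask's own s comes to 0.274 µM, with 46% of its coupling partner left. A neighbouring flask, the same in its other charges and its time, has 0.80 mM of coupling partner, less than its starting material. For that neighbour, sliding s down by the ash slope gives 0.204 µM, so V/P is 0.204, and sharing the partner charge between P and V gives 66.4% target and 13.6% uncatalysed product. That neighbour gives 65.6% target and 11.8% uncatalysed product, with its coupling partner at 0% and 22.6% of its starting material left.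

The numbers in the tables stem from a simulated flask with constants of no real substance; scatter was added.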